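If the row was to be trusted within the hour, I first had to know which given numbers move it.

| flask | left-handed substrate | right-handed substrate | gas | catalyst | remark | time |
|---|---|---|---|---|---|---|
| Monday's | 1 M | 1 M | 200 mM (held) | 1.2 mol% | run made earlier |  |
| Tuesday's | 1 M | 1 M | 200 mM (held) | 3.7 mol% | run made earlier |  |
| Wednesday's | 1 M | 1 M | 200 mM (held) | 13 mol% | run made earlier |  |
| ash | 1.0 M | 1.0 M | 200 mM (held) | 1 mol% |  | 5.0 min |
| cedar | 1.0 M | 1.0 M | 200 mM (held) | 2 mol% |  | 5.0 min |
| oak | 1.0 M | 1.0 M | 200 mM (held) | 4 mol% |  | 5.0 min |
| maple | 1.0 M | 1.0 M | 200 mM (held) | 8 mol% |  | 5.0 min |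
| larch | 1.0 M | 1.0 M | 200 mM (held) | 15 mol% |  | 5.0 min |

| run | time / min | left-handed product / % | left-handed substrate / % |
|---|---|---|---|
| Monday's | 0.200 | 2.1 | 47.9 |
| Monday's | 0.417 | 4.6 | 43.6 |
| Monday's | 0.667 | 9.8 | 41.1 |
| Monday's | 1.33 | 16.4 | 32.6 |
| Monday's | 2.50 | 27.9 | 22.9 |
| Tuesday's | 0.500 | 15.4 | 34.7 |
| Tuesday's | 1.00 | 25.4 | 23.7 |
| Tuesday's | 1.50 | 34.7 | 16.1 |
| Tuesday's | 2.00 | 40.1 | 9.3 |
| Tuesday's | 2.50 | 44.1 | 5.9 |
| Wednesday's | 0.500 | 25.6 | 24.5 |
| Wednesday's | 1.00 | 41.1 | 8.3 |
| Wednesday's | 1.50 | 47.7 | 1.0 |
| Wednesday's | 2.00 | 49.9 | 1.0 |
| Wednesday's | 2.50 | 50.5 | 0.2 |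

(each reading ± 0.5 percentage points)

- catalyst is single-handed; left-handed substrate and right-handed substrate are mirror images of each other, charged as a racemate, each of them at the stated concentration
- at the start none of partner is dissolved
- on the list of suspects stand: partner + catalyst + left-handed substrate -> catalyst + left-handed product; partner + catalyst + right-handed substrate -> catalyst + right-handed product; left-handed substrate <-> right-handed substrate; gas <-> partner; left-handed product <-> right-handed product; partner <-> dormant form
- a step back or a flat step of under half a point counts as no turn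
- "hardly changes" means that all values lie within two and a half points (for a concentration: within two and a half percent of the largest)

- amount of left-handed product at the end, in percent of the left-handed substrate and right-handed substrate together charged for ash, cedar, oak, maple, larch, in this order
- how that number moves from the first to the last of them (falls, then rises / falls all the way / hardly changes / rises, then falls / rises all the way)

1. The ceiling: in Tuesday's last reading, left-handed product and left-handed substrate summed to 50.0%. I took that as the limit for c(left-handed product). Larch's number stood or fell with it: larch had more catalyst than Wednesday's run, and Wednesday's k of 2.16 /min, cut to half, still left 0.223%.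

2. The pseudo-first-order constant k of left-handed substrate: this mattered at low loading. At Monday's k of 0.321 /min, read from its readings and reckoned out to 5.0 min, an error of 10% moved my c(left-handed product) by 1.6 percentage points.

3. The loading order n, the logarithm of the ratio of the k of two runs with the same substrate and gas charge over the logarithm of the ratio of their loadings, so that time drops out: with Tuesday's k of 0.886 /min, I read n as 0.902. It mattered little for ash: setting n to 1 moved ash by 0.31 points.

4. My number: I reckoned ash's k at 0.272 /min, which left 12.8% of left-handed substrate and gave 37.2% of left-handed product. Oak, from Tuesday's k, gave 49.6%.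

5. The forecast, which differs from my ash, gave 36.5%, 45.7%, 49.4%, 50%, 50%, and rises all the way: “Product therefore climbs towards the 50% ceiling”.

6. The flasks gave 36.6%, 46.0%, 49.6%, 50.0%, 50.0%, and rises all the way.

    partner + catalyst + left-handed substrate → catalyst + left-handed product (k = 3.30 /M²/s)
    partner + catalyst + right-handed substrate → catalyst + right-handed product (k = 1.70 /M²/s)
    left-handed substrate ⇌ right-handed substrate (k = 0.0210 /s)
    gas ⇌ partner, rate k4*(csat - [partner]) (kL = 0.240 /s)
    left-handed product ⇌ right-handed product (k = 0.0200 /s)
    partner ⇌ dormant form (K = 26.0, k = 0.00720 /s)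

In ash, the forward step from left-handed product to right-handed product had a half-life of 0.58 min, shorter than the run's 5.0 min. Yet at 1.79 min, each step taken net, left-handed product was still made 4.10 times faster than it was used up. Ash held 13.4% of left-handed substrate at 5.00 min, against my 12.8%. For cedar, n gave a k of 0.509 /min and 3.92% left, and cedar held 3.97%.

(The readings were generated by integration from invented constants; scatter was added.)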